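**Remarks on the chemistry**

- Compound 7 is used as dry monomeric formaldehyde, made just before use by cracking paraformaldehyde; the aqueous or polymeric forms would destroy or fail to trap the aluminium species.
- NMO is anhydrous N-methylmorpholine N-oxide, chosen as a less hazardous ligand for iBu2AlH in the role that hexamethylphosphoramide can also play. (−)-DAIB is (2S)-(−)-3-exo-(dimethylamino)isoborneol.
- The S descriptor of the benzylic carbon and the Z descriptors of both double bonds were re-derived from the target SMILES and from every intermediate; they are consistent and no structure needed correction. Compound 8 is named E only because aluminium outranks the ester carbon; its geometry is that of 10.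

## Structural features

The molecule is acyclic apart from one benzene ring: a 3,4,5-trimethoxyphenyl ring carries a benzylic carbinol carbon that also bears an ethyl group and an ester oxygen. That oxygen is acylated by a (Z)-2-(acyloxymethyl)but-2-enoic acid, and the CH2O branch at C2 of this central acid is in turn acylated by (Z)-2-methylbut-2-enoic acid, so the chain reads aryl carbinol, central enoate, CH2O, angelate. There is a single stereocentre, the S-configured benzylic carbon, so no stereocentres stand next to each other; the other stereochemical elements are two trisubstituted Z double bonds, each with its C4 methyl cis to its own ester carbonyl. Both double bonds have the less stable geometry and can drift to the E form under nucleophilic amines, base, acid or heat, and the central unit is in addition an allylic ester of the Morita–Baylis–Hillman type, open to SN2′ attack. The benzylic ester on an electron-rich ring can ionise under protic or Lewis acid, which would racemise the carbinol carbon or eliminate to a styrene, and it is sensitive to hydride and to hydrogenolysis. The real difficulty is therefore not the skeleton but bringing in the central C2=C3 double bond with Z geometry and carrying it, together with the optical purity of the carbinol, to the end. The key step exploits the fact that in the central enoate H-3 and the CH2O branch on C2 are cis (C4 methyl cis to the C1 carbonyl), which is the pattern left by syn addition of hydrogen to C3 and of a CH2OH unit to C2 of a but-2-ynoate.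

## Logic of the disconnections

13 to 10 and 11. The first cut is the acyl C–O bond between the oxygen of the CH2O branch and the carbonyl carbon of the terminal Z-enoyl group. The reason is that 11 is bought with its Z geometry in place, and that the acyl group most prone to Z-to-E drift and the allylic ester most open to SN2′ chemistry then exist only after the last step. The gain is five carbons and one Z double bond, leaving 10 with a free primary hydroxyl. The demand on the forward step is an acylation with no nucleophilic catalyst and no free strong acid, which is why 11 is activated as 12 under a hindered amine.

10 to 6 and 7. The C2–CH2OH bond and the C3–H bond of the central enoate are cut together. The reason is that a problem of double-bond geometry becomes a stereospecific syn addition to a triple bond. The gain is that one C–C bond and the Z double bond trace back to an alkyne without stereochemistry and a one-carbon electrophile, with no protecting group. The demands are conjugate delivery of hydride to C3 of 6 that spares the hindered ester carbonyl, capture of 8 at C2 on the hydrogen side before it equilibrates, and cold hydrolysis of 9.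

6 to 3 and 4. The acyl C–O bond between the ynoate carbonyl carbon and the benzylic oxygen is cut. The reason is that the benzylic C–O bond is not the one formed, so the configuration of 3 passes unchanged into 6. The gain is separation of the stereocentre from the four-carbon acid, both halves being simple. The demand is an activation of 4 (through 5) that is mild enough not to isomerise the triple bond to an allene, not to add nucleophiles to it, and never acidic enough to ionise the benzylic position.

3 to 1. The C–C bond between the carbinol carbon and the CH2 of the ethyl group is cut. The reason is that the only stereocentre then arises by face-selective addition of a two-carbon organozinc nucleophile to the prochiral carbonyl of 1 under a chiral amino-alcohol catalyst. The gain is an achiral aromatic aldehyde as the start. The demand is ethyl transfer to the Si face with a slow uncatalysed background, giving 2 and, after hydrolysis, 3.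

## Other disconnections considered

Alternative 1: The cut is the C–O bond between the benzylic carbon and the carboxylate oxygen of the central ester, combined with a retro-hydrogenation of the ethyl group to a vinyl group.
- Forward step: the arylallene 1,2,3-trimethoxy-5-(propa-1,2-dien-1-yl)benzene A2 and the complete acid (Z)-2-{[(Z)-2-methylbut-2-enoyl]oxymethyl}but-2-enoic acid A3 would be joined under [Rh(cod)Cl]2 and one enantiomer of DIOP, through a rhodium allyl species captured at its substituted end. This would give the branched ester (S)-1-(3,4,5-trimethoxyphenyl)prop-2-en-1-yl (Z)-2-{[(Z)-2-methylbut-2-enoyl]oxymethyl}but-2-enoate A1. Hydrogenation of the vinyl group of A1 (H2, RhCl(PPh3)3) would then give 13.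
- In its favour: the union is atom-economical, no acid has to be activated as an acyl donor, and the stereocentre and the last ester bond are made in one catalytic event without a preformed chiral alcohol. In convergence it is the better plan.
- Against it here: A3 must already hold both Z double bonds, so the geometric problem is moved and not solved, and A3 has to be freed from a carboxyl protecting group next to an allylic ester that reacts with nucleophiles and bases. A1 is at once benzylic and allylic on an electron-rich ring, so re-ionisation at rhodium could erode the enantiomeric purity or move the ester to the linear, conjugated position. The final hydrogenation must single out a terminal vinyl group beside two trisubstituted enoates without hydrogenolysis of the C–O bond.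
- Comparison: on structure both plans end with the same three fragments. On mechanism the alternative forms the stereocentre in a reversible allyl-metal manifold and offers nothing for the Z geometry, whereas the chosen plan forms the stereocentre irreversibly in step 1 and derives the Z geometry from a stereospecific addition. On step economy the alternative needs roughly twice as many steps (A2, A3, union, hydrogenation) as the four of the chosen plan.

Alternative 2: The cut is the C2=C3 double bond of the central enoate.
- Forward step: the phosphonate (S)-1-(3,4,5-trimethoxyphenyl)propyl 2-[bis(2,2,2-trifluoroethoxy)phosphoryl]-3-[(triisopropylsilyl)oxy]propanoate A5 would be deprotonated with KN(SiMe3)2 and 18-crown-6 and condensed with acetaldehyde A6. This would give (S)-1-(3,4,5-trimethoxyphenyl)propyl (Z)-2-{[(triisopropylsilyl)oxy]methyl}but-2-enoate A4, which after desilylation would join the chosen route at 10.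
- In its favour: the Z selectivity comes from a well-understood, kinetically controlled olefination; no hydride reagent comes near the benzylic ester; no gaseous aldehyde monomer is needed; and the hydroxyl arrives protected, so no metal alkoxide sits next to the new double bond. On handling and on chemoselectivity toward the ester it is the equal of the chosen plan or better.
- Against it here: A5 is branched at the α-carbon and carries a β-silyloxy group, so its anion can expel silyloxide in competition with olefination. α-Branched trifluoroethyl phosphonates are less dependable in Z selectivity with a small, enolisable aldehyde such as A6. A5 needs several steps from 3, and a fluoride- or acid-mediated desilylation must then be run on a base- and acid-sensitive molecule.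
- Comparison: structurally both plans converge on 10 and both leave the stereocentre remote and untouched, a point on which they are equal. Mechanistically the alternative relies on selection between two diastereomeric pathways, the chosen plan on the stereospecific course of a syn addition. In step economy the alternative needs about seven linear steps to 13 against four.

Alternative 3: The cut removes the carbonyl carbon of the central ester; the C1–C2 bond and the C1–O bond to the benzylic oxygen are both broken.
- Forward step: the vinyl iodide (Z)-tert-butyl[(2-iodobut-2-en-1-yl)oxy]dimethylsilane A8, carbon monoxide A9 and alcohol 3 would combine under PdCl2(PPh3)2 and iPr2NEt. This would give (S)-1-(3,4,5-trimethoxyphenyl)propyl (Z)-2-{[(tert-butyldimethylsilyl)oxy]methyl}but-2-enoate A7, which after desilylation would again meet the route at 10.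
- In its favour: the geometry is stored in an isolable iodide that can be purified and checked, and oxidative addition, migratory insertion of A9 and alcoholysis all retain it. On geometric security this alternative is the better plan, and like the chosen plan it never breaks the benzylic C–O bond.
- Against it here: alkoxycarbonylation is at its best with a simple alcohol in large excess, whereas 3 is hindered, secondary and the valuable partner, so capture of the acylpalladium species is expected to be slow and to compete with its decay. A9 is a toxic gas. A8 takes about three steps on its own and the silyl group costs a further deprotection.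
- Comparison: structurally both plans reach 10. Mechanistically, retention at an sp2 carbon–palladium bond is at least as trustworthy as the kinetic trapping of 8. In step economy the alternative has a longest linear sequence of about six steps and about seven in all, against four.

Key step: step 3

## Steps

Step 1
Reactants: 1 3,4,5-trimethoxybenzaldehyde
Product: 3 (S)-1-(3,4,5-trimethoxyphenyl)propan-1-ol, via ethylzinc alkoxide 2 (not isolated)
Conditions: Et2Zn (2 equiv, 1 M in toluene), (−)-DAIB (5 mol%), toluene, 0 °C; then sat. aq NH4Cl
Reagents that add atoms: diethylzinc, CC[Zn]CC
Why: Catalytic enantioselective 1,2-addition of a dialkylzinc to an aromatic aldehyde under amino-alcohol ligand acceleration; the zinc aminoalkoxide formed from (−)-DAIB holds aldehyde and Et2Zn in a dinuclear assembly that transfers ethyl to the Si face, which sets the S configuration of the new carbinol carbon, while the uncatalysed addition is slow at 0 °C.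

Step 2
Reactants: 3 (S)-1-(3,4,5-trimethoxyphenyl)propan-1-ol; 4 but-2-ynoic acid
Product: 6 (S)-1-(3,4,5-trimethoxyphenyl)propyl but-2-ynoate, via O-acylisourea 5 (not isolated)
Conditions: DCC (1.2 equiv), DMAP (5 mol%), CH2Cl2, −20 → 0 °C
Reagents that add atoms: N,N'-dicyclohexylcarbodiimide, C(=NC1CCCCC1)=NC1CCCCC1 (its atoms are held in intermediate 5 only and leave as the urea)
Why: Steglich esterification; the acid is activated as 5 and the acyl group is transferred to the hydroxyl oxygen of 3, so the benzylic C–O bond is never broken and the S configuration is carried over. Low temperature and a small charge of DMAP hold back conjugate addition to the activated ynoate and its isomerisation to the allenoate.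

Step 3
Reactants: 6 (S)-1-(3,4,5-trimethoxyphenyl)propyl but-2-ynoate; 7 formaldehyde (dry monomer)
Product: 10 (S)-1-(3,4,5-trimethoxyphenyl)propyl (Z)-2-(hydroxymethyl)but-2-enoate, via alpha-alumino enoate 8 (not isolated), via aluminium alkoxide 9 (not isolated)
Conditions: iBu2AlH (1.3 equiv), anhydrous NMO (2.6 equiv), THF, 0 °C; then 7 (gas in N2 stream, excess), −20 → 0 °C; aq potassium sodium tartrate, 0 °C
Reagents that add atoms: diisobutylaluminium hydride, CC(C)C[AlH]CC(C)C (only its hydride stays in 10; aluminium and the isobutyl groups are held in intermediates 8 and 9 and are lost on hydrolysis)
Why: This is a conjugate hydroalumination of an alkynoate with aldol trapping (vinylalumination), closely related to the reductive aldol of ynoates mediated by [(Ph3P)CuH]6. The N-oxide ligand makes iBu2AlH a tempered Lewis acid and a conjugate hydride donor, so hydride adds to C3 of 6 and gives 8, the C-bound form of the aluminium allenolate, with H and Al on the same side of the double bond. C2 of 8 then adds to the carbonyl carbon of 7 in an aldol step to give alkoxide 9, and cold hydrolysis releases 10. No ring is closed and no stereocentre is created; the element set here is the Z geometry of C2=C3. It is set kinetically: the nucleophilic lobe at C2 lies in the plane of the C3 substituents and the small electrophile enters past the C3 hydrogen and not past the C3 methyl, so CH2OH ends cis to H and the methyl cis to the ester carbonyl, a net syn addition of H and CH2OH across the triple bond. The step needs 1,4- and not 1,2-delivery of hydride, which the ligand on aluminium and the steric shielding of the secondary benzylic ester carbonyl should secure, and only a small excess of hydride is used, the rest of which 7 consumes. The benzylic stereocentre carries no acidic hydrogen, is separated from the reacting carbons by the ester group and should not ionise under the weakly Lewis acidic ligated aluminium. Reaction at or below 0 °C and a prompt quench with aqueous potassium sodium tartrate keep 9 from equilibrating to the E isomer.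

Step 4
Reactants: 10 (S)-1-(3,4,5-trimethoxyphenyl)propyl (Z)-2-(hydroxymethyl)but-2-enoate; 11 (Z)-2-methylbut-2-enoic acid (angelic acid)
Product: 13 (S)-1-(3,4,5-trimethoxyphenyl)propyl (Z)-2-({[(Z)-2-methylbut-2-enoyl]oxy}methyl)but-2-enoate, via mixed anhydride 12 (not isolated)
Conditions: 11 (1.5 equiv), 2,4,6-Cl3C6H2COCl (1.5 equiv), iPr2NEt (3.2 equiv), toluene, 23 °C; then 10, 65 °C
Reagents that add atoms: 2,4,6-trichlorobenzoyl chloride, O=C(Cl)c1c(Cl)cc(Cl)cc1Cl (its aroyl group is held in intermediate 12 only and leaves as the acid)
Why: Acylation of a primary alcohol by a mixed carboxylic anhydride (Yamaguchi-type activation run without a nucleophilic catalyst); the alcohol attacks the angeloyl carbonyl because the other carbonyl is shielded by two ortho chlorines. With no DMAP there is no acylammonium species, the usual channel for Z-to-E isomerisation of the angeloyl group and for SN2′ scrambling of the allylic ester, and the hindered amine only binds the acid set free, which protects the acid-sensitive benzylic ester.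

## Compound list

1 | 3,4,5-trimethoxybenzaldehyde | COc1cc(C=O)cc(OC)c1OC | starting material
2 | ethylzinc (S)-1-(3,4,5-trimethoxyphenyl)propan-1-olate (formed in the flask, not isolated) | CC[Zn]O[C@@H](CC)c1cc(OC)c(OC)c(OC)c1 | intermediate
3 | (S)-1-(3,4,5-trimethoxyphenyl)propan-1-ol | O[C@@H](CC)c1cc(OC)c(OC)c(OC)c1 | intermediate
4 | but-2-ynoic acid | CC#CC(=O)O | starting material
5 | O-(but-2-ynoyl)-N,N'-dicyclohexylisourea (formed in the flask, not isolated) | CC#CC(=O)OC(=NC1CCCCC1)NC1CCCCC1 | intermediate
6 | (S)-1-(3,4,5-trimethoxyphenyl)propyl but-2-ynoate | CC#CC(=O)O[C@@H](CC)c1cc(OC)c(OC)c(OC)c1 | intermediate
7 | formaldehyde (dry monomer from paraformaldehyde) | C=O | starting material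
8 | (S)-1-(3,4,5-trimethoxyphenyl)propyl (E)-2-(diisobutylalumanyl)but-2-enoate, the C-bound form of the aluminium allenolate (formed in the flask, not isolated) | C/C=C(/[Al](CC(C)C)CC(C)C)C(=O)O[C@@H](CC)c1cc(OC)c(OC)c(OC)c1 | intermediate
9 | (S)-1-(3,4,5-trimethoxyphenyl)propyl (Z)-2-{[(diisobutylalumanyl)oxy]methyl}but-2-enoate (formed in the flask, not isolated) | CC(C)C[Al](CC(C)C)OC/C(=C/C)C(=O)O[C@@H](CC)c1cc(OC)c(OC)c(OC)c1 | intermediate
10 | (S)-1-(3,4,5-trimethoxyphenyl)propyl (Z)-2-(hydroxymethyl)but-2-enoate | OC/C(=C/C)C(=O)O[C@@H](CC)c1cc(OC)c(OC)c(OC)c1 | intermediate
11 | (Z)-2-methylbut-2-enoic acid (angelic acid) | C/C=C(/C)C(=O)O | starting material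
12 | (Z)-2-methylbut-2-enoic 2,4,6-trichlorobenzoic anhydride (formed in the flask, not isolated) | C/C=C(/C)C(=O)OC(=O)c1c(Cl)cc(Cl)cc1Cl | intermediate
13 | (S)-1-(3,4,5-trimethoxyphenyl)propyl (Z)-2-({[(Z)-2-methylbut-2-enoyl]oxy}methyl)but-2-enoate | C/C=C(/C)C(=O)OC/C(=C/C)C(=O)O[C@@H](CC)c1cc(OC)c(OC)c(OC)c1 | target

## Step count and least certain steps

Total step count: 4. Longest linear sequence: 4 steps (1 → 3 → 6 → 10 → 13); 4, 7 and 11 are bought.

Step 3 (key step). The most likely failures are three: hydride delivery to the ester carbonyl in competition with conjugate addition, which would cleave the chiral alcohol from the molecule; incomplete capture of 8 by 7, so that protonation at C2 takes the place of hydroxymethylation; and leakage of geometry by equilibration of the allenolate or of 9 before the quench. The cause is that the hydride source is also a carbonyl-reducing agent and that the Z isomer is the kinetic and not the thermodynamic product. Changing the ligand to hexamethylphosphoramide or the hydride source to [(Ph3P)CuH]6 would alter conditions only. The fallback separates the two bond formations and fixes the geometry in isolable compounds. Starting from 6, syn hydrostannation with Bu3SnH under Pd(PPh3)4 in THF at 0 °C should place tin at C2 and give (S)-1-(3,4,5-trimethoxyphenyl)propyl (E)-2-(tributylstannyl)but-2-enoate F1. Iododestannylation with I2 in CH2Cl2 at 0 °C should give, with retention, (S)-1-(3,4,5-trimethoxyphenyl)propyl (E)-2-iodobut-2-enoate F2. Stille coupling of F2 with Bu3SnCH2OH under Pd(PPh3)4 in dioxane at 80 °C should install the hydroxymethyl group with retention and return to the route at 10.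

Step 4. The most likely failures are Z-to-E isomerisation of the angeloyl group while it is activated, SN2′-type scrambling at the central allylic ester, and acid-induced ionisation of the benzylic ester during heating. The cause is that an activated angeloyl derivative can add and lose nucleophiles at C3, and that an arenecarboxylic acid is released at 65 °C. The fallback reverses the roles of the partners: starting from 10 and 11, a Mitsunobu esterification (PPh3, diisopropyl azodicarboxylate, THF, 0 °C) activates the primary alcohol as an alkoxyphosphonium and lets 11 react as its carboxylate, so that no activated acyl derivative of 11 is formed at all. It arrives directly at 13 and makes no new compound on its way (F0).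

Step 2. The most likely failures are conjugate addition of DMAP or of the alcohol to the activated ynoate, base-induced isomerisation to the allenoate, and rearrangement of 5 to an unreactive N-acylurea. The cause is that acyl activation also raises the electrophilicity of C3 and the acidity of C4. The fallback forms the C1–C2 bond of the ynoate in place of the ester C–O bond. Starting from 3, 1,1'-carbonyldiimidazole in THF at 23 °C should give (S)-1-(3,4,5-trimethoxyphenyl)propyl 1H-imidazole-1-carboxylate F3, and prop-1-ynylmagnesium bromide in THF at −78 → −20 °C should then displace imidazole from F3 and return to the route at 6.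

Step 1. The most likely failure is insufficient face selection, through uncatalysed background addition or through hydride transfer from the ethylzinc reagent in place of ethyl transfer. Either would erode the enantiomeric purity, and no later step creates a second stereocentre that would allow an upgrade. The fallback replaces carbon transfer by hydride transfer as the enantio-determining event. Starting from 1, addition of EtMgBr in THF at 0 °C should give racemic 1-(3,4,5-trimethoxyphenyl)propan-1-ol F4, oxidation with MnO2 in CH2Cl2 should give 1-(3,4,5-trimethoxyphenyl)propan-1-one F5, and asymmetric transfer hydrogenation of F5 with RuCl(p-cymene)[(S,S)-TsDPEN] in HCO2H/Et3N should return to the route at 3.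

## Further compounds

F1 | step 3 | (S)-1-(3,4,5-trimethoxyphenyl)propyl (E)-2-(tributylstannyl)but-2-enoate | C/C=C(/[Sn](CCCC)(CCCC)CCCC)C(=O)O[C@@H](CC)c1cc(OC)c(OC)c(OC)c1
F2 | step 3 | (S)-1-(3,4,5-trimethoxyphenyl)propyl (E)-2-iodobut-2-enoate | C/C=C(/I)C(=O)O[C@@H](CC)c1cc(OC)c(OC)c(OC)c1
F0 | step 4 | none | none
F3 | step 2 | (S)-1-(3,4,5-trimethoxyphenyl)propyl 1H-imidazole-1-carboxylate | O=C(O[C@@H](CC)c1cc(OC)c(OC)c(OC)c1)n1ccnc1
F4 | step 1 | racemic 1-(3,4,5-trimethoxyphenyl)propan-1-ol | CCC(O)c1cc(OC)c(OC)c(OC)c1
F5 | step 1 | 1-(3,4,5-trimethoxyphenyl)propan-1-one | CCC(=O)c1cc(OC)c(OC)c(OC)c1
A1 | alternative 1 | (S)-1-(3,4,5-trimethoxyphenyl)prop-2-en-1-yl (Z)-2-{[(Z)-2-methylbut-2-enoyl]oxymethyl}but-2-enoate | C/C=C(/C)C(=O)OC/C(=C/C)C(=O)O[C@@H](C=C)c1cc(OC)c(OC)c(OC)c1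
A2 | alternative 1 | 1,2,3-trimethoxy-5-(propa-1,2-dien-1-yl)benzene | C=C=Cc1cc(OC)c(OC)c(OC)c1
A3 | alternative 1 | (Z)-2-{[(Z)-2-methylbut-2-enoyl]oxymethyl}but-2-enoic acid | C/C=C(/C)C(=O)OC/C(=C/C)C(=O)O
A4 | alternative 2 | (S)-1-(3,4,5-trimethoxyphenyl)propyl (Z)-2-{[(triisopropylsilyl)oxy]methyl}but-2-enoate | CC(C)[Si](C(C)C)(C(C)C)OC/C(=C/C)C(=O)O[C@@H](CC)c1cc(OC)c(OC)c(OC)c1
A5 | alternative 2 | (S)-1-(3,4,5-trimethoxyphenyl)propyl 2-[bis(2,2,2-trifluoroethoxy)phosphoryl]-3-[(triisopropylsilyl)oxy]propanoate (mixture at the phosphonate carbon) | CC(C)[Si](C(C)C)(C(C)C)OCC(C(=O)O[C@@H](CC)c1cc(OC)c(OC)c(OC)c1)P(=O)(OCC(F)(F)F)OCC(F)(F)F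
A6 | alternative 2 | acetaldehyde | CC=O
A7 | alternative 3 | (S)-1-(3,4,5-trimethoxyphenyl)propyl (Z)-2-{[(tert-butyldimethylsilyl)oxy]methyl}but-2-enoate | CC(C)(C)[Si](C)(C)OC/C(=C/C)C(=O)O[C@@H](CC)c1cc(OC)c(OC)c(OC)c1
A8 | alternative 3 | (Z)-tert-butyl[(2-iodobut-2-en-1-yl)oxy]dimethylsilane | C/C=C(\I)CO[Si](C)(C)C(C)(C)C
A9 | alternative 3 | carbon monoxide | [C-]#[O+]
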